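**Plan**
1. Retrosynthetic cuts, in order: the six O-protecting bonds; the aryl–acyl bond C4–C4a of ring C; the aryl–vinyl bond of the chalcone arm (Heck); the O1–C2 aryl ether bond (Mitsunobu); the C2–C3 bond (auxiliary aldol).
2. Forward: the aldol joins the ring-B aldehyde to the bromoarylacetyl imide (C2–C3); reduction and silylation; Mitsunobu attaches the ring-A phenol (O1–C2); desilylation and oxidation give the 3-aryloxy acid; Heck adds the enone arm; ring C is closed last; one deprotection step.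
3. Enabling feature: ring A is a phloroglucinol triether, so in the open precursor the two carbons ortho to O1 (C4a and its twin C8) are equivalent and each is ortho/para to three oxygens. A six-ring acylation from C4 is therefore mild, can only give the 5,7-dioxygenated chromanone, and can be run late on the complete skeleton.
4. C3 lies α to the ketone formed in that step, so the 2,3-trans (diequatorial diaryl) arrangement is also the thermodynamic one.
5. Stereochemistry: the aldol sets the carbinol (S) and the aryl-bearing carbon; Mitsunobu inversion turns the carbinol into C2 (R); C3 (S) is carried from the aldol and backed by equilibration; the E-alkene comes from the Heck step.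
6. Protecting groups: benzyl ethers on five phenols; a tert-butyl carbonate on the ring-B phenol keeps the benzylic C2–O bond from ionising under acid.

Key step: step 11

Remark: the five building blocks used as starting materials are taken as catalogue compounds; the target is read as the 2,3-trans (2R,3S) flavanone that the SMILES encodes.

**Route**

Step 1
Reactants: 1 2-(5-bromo-2-hydroxyphenyl)acetic acid
Product: 2 2-[2-(benzyloxy)-5-bromophenyl]acetic acid
Conditions: BnBr (1.1 equiv), NaOH (2.2 equiv), EtOH–H2O, reflux; then HCl (aq) to pH 2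
Reagents that add atoms: benzyl bromide (BrCc1ccccc1)
Why: Williamson ether synthesis: in aqueous-alcoholic NaOH the phenoxide of the dianion is far more nucleophilic than the carboxylate, so benzyl bromide should alkylate the phenol oxygen, and any benzyl ester formed is saponified in the same pot.

Step 2
Reactants: 2 2-[2-(benzyloxy)-5-bromophenyl]acetic acid; 3 (S)-4-benzyl-1,3-oxazolidin-2-one
Product: 5 (S)-4-benzyl-3-{2-[2-(benzyloxy)-5-bromophenyl]acetyl}-1,3-oxazolidin-2-one, via mixed pivalic anhydride 4 (not isolated)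
Conditions: PivCl, Et3N, THF, −20 °C; then 3, LiCl, −20 °C → rt
Reagents that add atoms: none
Why: N-acylation of the oxazolidinone through the mixed pivalic anhydride (LiCl/Et3N activation) is the standard mild entry to N-acyl oxazolidinones and is regioselective because the hindered pivaloyl carbonyl is not attacked.

Step 3
Reactants: 5 (S)-4-benzyl-3-{2-[2-(benzyloxy)-5-bromophenyl]acetyl}-1,3-oxazolidin-2-one; 6 tert-butyl 4-formylphenyl carbonate
Product: 8 (S)-4-benzyl-3-[(2S,3S)-2-[2-(benzyloxy)-5-bromophenyl]-3-{4-[(tert-butoxycarbonyl)oxy]phenyl}-3-hydroxypropanoyl]-1,3-oxazolidin-2-one, via Z-dibutylboron enolate 7 (not isolated)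
Conditions: Bu2BOTf, i-Pr2NEt, CH2Cl2, −78 → 0 °C; 6, −78 → 0 °C; then pH 7 buffer, MeOH, 30% H2O2, 0 °C
Reagents that add atoms: none
Why: Evans syn-aldol reaction: the Z-boron enolate reacts through a chair Zimmerman–Traxler transition state on the enolate face away from the benzyl group of the auxiliary, which should set both new centres (2S,3S), the carbinol centre being the future C2 and the aryl-bearing centre the future C3.

Step 4
Reactants: 8 (S)-4-benzyl-3-[(2S,3S)-2-[2-(benzyloxy)-5-bromophenyl]-3-{4-[(tert-butoxycarbonyl)oxy]phenyl}-3-hydroxypropanoyl]-1,3-oxazolidin-2-one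
Product: 9 tert-butyl 4-[(1S,2R)-2-[2-(benzyloxy)-5-bromophenyl]-1,3-dihydroxypropyl]phenyl carbonate
Conditions: LiBH4, MeOH (1 equiv), THF, 0 °C
Reagents that add atoms: none
Why: Reductive cleavage of the auxiliary: LiBH4 should reduce the activated exocyclic imide carbonyl at 0 °C much faster than the hindered aryl tert-butyl carbonate, freeing the primary alcohol without touching either stereocentre.

Step 5
Reactants: 9 tert-butyl 4-[(1S,2R)-2-[2-(benzyloxy)-5-bromophenyl]-1,3-dihydroxypropyl]phenyl carbonate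
Product: 10 tert-butyl 4-[(1S,2R)-2-[2-(benzyloxy)-5-bromophenyl]-3-[(tert-butyldimethylsilyl)oxy]-1-hydroxypropyl]phenyl carbonate
Conditions: TBSCl, imidazole, CH2Cl2, 0 °C
Reagents that add atoms: tert-butyldimethylsilyl chloride (CC(C)(C)[Si](C)(C)Cl)
Why: Selective silylation: the unhindered primary hydroxyl reacts with TBSCl far faster than the β-branched secondary benzylic hydroxyl, which is left free for the next step.

Step 6
Reactants: 10 tert-butyl 4-[(1S,2R)-2-[2-(benzyloxy)-5-bromophenyl]-3-[(tert-butyldimethylsilyl)oxy]-1-hydroxypropyl]phenyl carbonate; 11 3,5-bis(benzyloxy)phenol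
Product: 12 tert-butyl 4-[(1R,2R)-2-[2-(benzyloxy)-5-bromophenyl]-1-[3,5-bis(benzyloxy)phenoxy]-3-[(tert-butyldimethylsilyl)oxy]propyl]phenyl carbonate
Conditions: PPh3, DIAD, toluene, 0 °C → rt
Reagents that add atoms: none
Why: Mitsunobu etherification: SN2 attack of the phenol on the alkoxyphosphonium ion should invert the carbinol centre to R (the C2 configuration of the target), the electron-poor carbonate-bearing ring disfavouring ionisation and the absence of a carbonyl-activated β-hydrogen disfavouring elimination.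

Step 7
Reactants: 12 tert-butyl 4-[(1R,2R)-2-[2-(benzyloxy)-5-bromophenyl]-1-[3,5-bis(benzyloxy)phenoxy]-3-[(tert-butyldimethylsilyl)oxy]propyl]phenyl carbonate
Product: 13 tert-butyl 4-[(1R,2R)-2-[2-(benzyloxy)-5-bromophenyl]-1-[3,5-bis(benzyloxy)phenoxy]-3-hydroxypropyl]phenyl carbonate
Conditions: HF·pyridine, pyridine, THF, 0 °C → rt
Reagents that add atoms: none
Why: Fluoride cleavage of the primary silyl ether: buffered HF·pyridine removes the alkyl TBS group while the aryl benzyl ethers, the aryl carbonate and the benzylic aryl ether are inert.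

Step 8
Reactants: 13 tert-butyl 4-[(1R,2R)-2-[2-(benzyloxy)-5-bromophenyl]-1-[3,5-bis(benzyloxy)phenoxy]-3-hydroxypropyl]phenyl carbonate
Product: 14 (2S,3R)-2-[2-(benzyloxy)-5-bromophenyl]-3-[3,5-bis(benzyloxy)phenoxy]-3-{4-[(tert-butoxycarbonyl)oxy]phenyl}propanoic acid
Conditions: TEMPO (20 mol %), PhI(OAc)2, MeCN–H2O (1:1), rt
Reagents that add atoms: water (O)
Why: TEMPO-catalysed oxidation with PhI(OAc)2 in wet acetonitrile takes the primary alcohol through the aldehyde hydrate to the acid under near-neutral conditions, so the β-aryloxy group should not be eliminated and the electron-rich rings should not be attacked.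

Step 9
Reactants: 15 1-[2,4-bis(benzyloxy)phenyl]ethan-1-one
Product: 16 1-[2,4-bis(benzyloxy)phenyl]prop-2-en-1-one
Conditions: (CH2O)n, i-Pr2NH·CF3CO2H, CF3CO2H (cat.), THF, reflux
Reagents that add atoms: paraformaldehyde as formaldehyde (C=O)
Why: Mannich-type α-methylenation: the secondary ammonium salt and formaldehyde give an iminium ion that is attacked by the enol of the aryl methyl ketone, and β-elimination of the amine from the Mannich base delivers the vinyl ketone.

Step 10
Reactants: 14 (2S,3R)-2-[2-(benzyloxy)-5-bromophenyl]-3-[3,5-bis(benzyloxy)phenoxy]-3-{4-[(tert-butoxycarbonyl)oxy]phenyl}propanoic acid; 16 1-[2,4-bis(benzyloxy)phenyl]prop-2-en-1-one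
Product: 17 (2S,3R)-2-{2-(benzyloxy)-5-[(E)-3-[2,4-bis(benzyloxy)phenyl]-3-oxoprop-1-en-1-yl]phenyl}-3-[3,5-bis(benzyloxy)phenoxy]-3-{4-[(tert-butoxycarbonyl)oxy]phenyl}propanoic acid
Conditions: Pd(OAc)2 (5 mol %), P(o-tol)3 (10 mol %), Et3N, DMF, 90 °C
Reagents that add atoms: none
Why: Mizoroki–Heck reaction: oxidative addition of the aryl bromide to zerovalent palladium, insertion of the terminal electron-poor alkene at its CH2 end and syn β-hydride elimination should give the E-enone, with the carboxylate, the carbonate and the benzyl ethers as spectators.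

Step 11
Reactants: 17 (2S,3R)-2-{2-(benzyloxy)-5-[(E)-3-[2,4-bis(benzyloxy)phenyl]-3-oxoprop-1-en-1-yl]phenyl}-3-[3,5-bis(benzyloxy)phenoxy]-3-{4-[(tert-butoxycarbonyl)oxy]phenyl}propanoic acid
Product: 19 tert-butyl 4-[(2R,3S)-5,7-bis(benzyloxy)-3-{2-(benzyloxy)-5-[(E)-3-[2,4-bis(benzyloxy)phenyl]-3-oxoprop-1-en-1-yl]phenyl}-4-oxo-3,4-dihydro-2H-chromen-2-yl]phenyl carbonate, via mixed trifluoroacetic anhydride 18 (not isolated)
Conditions: (CF3CO)2O, CH2Cl2, 0 °C → rt; NaHCO3 (aq) work-up
Reagents that add atoms: none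
Why: Trifluoroacetic anhydride converts the acid into the mixed anhydride 18, whose acyl carbon (C4) is attacked by the ortho carbon (C4a) of the 3,5-bis(benzyloxy)phenoxy ring in an intramolecular Friedel–Crafts acylation (Wheland intermediate, then loss of a proton). The closest known reaction type is the cyclisation of 3-aryloxypropanoic acids to chroman-4-ones. Ring C closes in the 6-exo-trig mode (C4a onto the anhydride carbonyl, leaving group outside the new ring). No bond to C2 is made or broken, so its R configuration is carried over from step 6; C3 arrives S from the aldol and, being α to the new ketone and enolisable, this trans (diequatorial 2,3-diaryl) arrangement is also the thermodynamic one, so any C3 epimer should drain to the same product. The step needs C-acylation of ring A to beat acylation of the other arenes, attack on the enone and ionisation of the benzylic C2–O bond: ring A is the only ring with three donor oxygens and offers two equivalent positions at six-ring distance, closure onto ring B would be a five-ring onto a carbonate-deactivated arene, and the same carbonate keeps C2 from ionising in trifluoroacetic acid.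

Step 12
Reactants: 19 tert-butyl 4-[(2R,3S)-5,7-bis(benzyloxy)-3-{2-(benzyloxy)-5-[(E)-3-[2,4-bis(benzyloxy)phenyl]-3-oxoprop-1-en-1-yl]phenyl}-4-oxo-3,4-dihydro-2H-chromen-2-yl]phenyl carbonate
Product: 20 (2R,3S)-3-{5-[(E)-3-(2,4-dihydroxyphenyl)-3-oxoprop-1-en-1-yl]-2-hydroxyphenyl}-5,7-dihydroxy-2-(4-hydroxyphenyl)-2,3-dihydro-4H-chromen-4-one
Conditions: BCl3, C6HMe5, CH2Cl2, −78 °C; then MeOH, −78 °C → rt
Reagents that add atoms: none
Why: Lewis-acid debenzylation: BCl3 ionises the five aryl benzyl ethers at −78 °C and pentamethylbenzene traps the benzyl cations so that neither the enone nor the electron-rich rings are benzylated, the intact carbonate keeps C2 from ionising during this stage, and the HCl–MeOH formed on quenching should then remove the tert-butyl carbonate by acidolysis.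

**Compound list**
1 | 2-(5-bromo-2-hydroxyphenyl)acetic acid | OC(=O)Cc1cc(Br)ccc1O | starting material
2 | 2-[2-(benzyloxy)-5-bromophenyl]acetic acid | OC(=O)Cc1cc(Br)ccc1OCc1ccccc1 | intermediate
3 | (S)-4-benzyl-1,3-oxazolidin-2-one | O=C1N[C@@H](Cc2ccccc2)CO1 | starting material
4 | 2-[2-(benzyloxy)-5-bromophenyl]acetic pivalic anhydride | CC(C)(C)C(=O)OC(=O)Cc1cc(Br)ccc1OCc1ccccc1 | intermediate
5 | (S)-4-benzyl-3-{2-[2-(benzyloxy)-5-bromophenyl]acetyl}-1,3-oxazolidin-2-one | O=C(Cc1cc(Br)ccc1OCc1ccccc1)N1[C@@H](Cc2ccccc2)COC1=O | intermediate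
6 | tert-butyl 4-formylphenyl carbonate | O=Cc1ccc(OC(=O)OC(C)(C)C)cc1 | starting material
7 | Z-dibutylboron enolate of 5 | CCCCB(CCCC)O/C(=C\c1cc(Br)ccc1OCc1ccccc1)N1[C@@H](Cc2ccccc2)COC1=O | intermediate
8 | (S)-4-benzyl-3-[(2S,3S)-2-[2-(benzyloxy)-5-bromophenyl]-3-{4-[(tert-butoxycarbonyl)oxy]phenyl}-3-hydroxypropanoyl]-1,3-oxazolidin-2-one | O=C([C@@H](c1cc(Br)ccc1OCc1ccccc1)[C@H](O)c1ccc(OC(=O)OC(C)(C)C)cc1)N1[C@@H](Cc2ccccc2)COC1=O | intermediate
9 | tert-butyl 4-[(1S,2R)-2-[2-(benzyloxy)-5-bromophenyl]-1,3-dihydroxypropyl]phenyl carbonate | OC[C@@H](c1cc(Br)ccc1OCc1ccccc1)[C@H](O)c1ccc(OC(=O)OC(C)(C)C)cc1 | intermediate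
10 | tert-butyl 4-[(1S,2R)-2-[2-(benzyloxy)-5-bromophenyl]-3-[(tert-butyldimethylsilyl)oxy]-1-hydroxypropyl]phenyl carbonate | CC(C)(C)[Si](C)(C)OC[C@@H](c1cc(Br)ccc1OCc1ccccc1)[C@H](O)c1ccc(OC(=O)OC(C)(C)C)cc1 | intermediate
11 | 3,5-bis(benzyloxy)phenol | Oc1cc(OCc2ccccc2)cc(OCc2ccccc2)c1 | starting material
12 | tert-butyl 4-[(1R,2R)-2-[2-(benzyloxy)-5-bromophenyl]-1-[3,5-bis(benzyloxy)phenoxy]-3-[(tert-butyldimethylsilyl)oxy]propyl]phenyl carbonate | CC(C)(C)[Si](C)(C)OC[C@@H](c1cc(Br)ccc1OCc1ccccc1)[C@@H](Oc1cc(OCc2ccccc2)cc(OCc2ccccc2)c1)c1ccc(OC(=O)OC(C)(C)C)cc1 | intermediate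
13 | tert-butyl 4-[(1R,2R)-2-[2-(benzyloxy)-5-bromophenyl]-1-[3,5-bis(benzyloxy)phenoxy]-3-hydroxypropyl]phenyl carbonate | OC[C@@H](c1cc(Br)ccc1OCc1ccccc1)[C@@H](Oc1cc(OCc2ccccc2)cc(OCc2ccccc2)c1)c1ccc(OC(=O)OC(C)(C)C)cc1 | intermediate
14 | (2S,3R)-2-[2-(benzyloxy)-5-bromophenyl]-3-[3,5-bis(benzyloxy)phenoxy]-3-{4-[(tert-butoxycarbonyl)oxy]phenyl}propanoic acid | OC(=O)[C@@H](c1cc(Br)ccc1OCc1ccccc1)[C@@H](Oc1cc(OCc2ccccc2)cc(OCc2ccccc2)c1)c1ccc(OC(=O)OC(C)(C)C)cc1 | intermediate
15 | 1-[2,4-bis(benzyloxy)phenyl]ethan-1-one | CC(=O)c1ccc(OCc2ccccc2)cc1OCc1ccccc1 | starting material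
16 | 1-[2,4-bis(benzyloxy)phenyl]prop-2-en-1-one | C=CC(=O)c1ccc(OCc2ccccc2)cc1OCc1ccccc1 | intermediate
17 | (2S,3R)-2-{2-(benzyloxy)-5-[(E)-3-[2,4-bis(benzyloxy)phenyl]-3-oxoprop-1-en-1-yl]phenyl}-3-[3,5-bis(benzyloxy)phenoxy]-3-{4-[(tert-butoxycarbonyl)oxy]phenyl}propanoic acid | OC(=O)[C@@H](c1cc(/C=C/C(=O)c2ccc(OCc3ccccc3)cc2OCc2ccccc2)ccc1OCc1ccccc1)[C@@H](Oc1cc(OCc2ccccc2)cc(OCc2ccccc2)c1)c1ccc(OC(=O)OC(C)(C)C)cc1 | intermediate
18 | mixed anhydride of 17 with trifluoroacetic acid | O=C(OC(=O)C(F)(F)F)[C@@H](c1cc(/C=C/C(=O)c2ccc(OCc3ccccc3)cc2OCc2ccccc2)ccc1OCc1ccccc1)[C@@H](Oc1cc(OCc2ccccc2)cc(OCc2ccccc2)c1)c1ccc(OC(=O)OC(C)(C)C)cc1 | intermediate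
19 | tert-butyl 4-[(2R,3S)-5,7-bis(benzyloxy)-3-{2-(benzyloxy)-5-[(E)-3-[2,4-bis(benzyloxy)phenyl]-3-oxoprop-1-en-1-yl]phenyl}-4-oxo-3,4-dihydro-2H-chromen-2-yl]phenyl carbonate | O=C(/C=C/c1ccc(OCc2ccccc2)c([C@@H]2C(=O)c3c(OCc4ccccc4)cc(OCc4ccccc4)cc3O[C@H]2c2ccc(OC(=O)OC(C)(C)C)cc2)c1)c1ccc(OCc2ccccc2)cc1OCc1ccccc1 | intermediate
20 | (2R,3S)-3-{5-[(E)-3-(2,4-dihydroxyphenyl)-3-oxoprop-1-en-1-yl]-2-hydroxyphenyl}-5,7-dihydroxy-2-(4-hydroxyphenyl)-2,3-dihydro-4H-chromen-4-one | O=C(/C=C/c1ccc(O)c([C@@H]2C(=O)c3c(O)cc(O)cc3O[C@H]2c2ccc(O)cc2)c1)c1ccc(O)cc1O | target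

**Step count**
Total steps: 12. Longest linear sequence: 11 steps (steps 1–8 and 10–12; step 9 is the side branch).

**Steps most likely to fail**

Step 6 (Mitsunobu etherification). The alkoxyphosphonium ion at the hindered, β-branched benzylic carbon may lose the neighbouring benzylic proton (elimination to the stilbene) faster than the phenol displaces it, or partly ionise so that inversion is incomplete. The fallback sets out from 10 and comes back at 12; it forms the C–O bond at the aryl carbon, so the carbinol centre is not touched. Dess–Martin oxidation of 10 should give aryl ketone F1. Corey–Bakshi–Shibata reduction [2-methyl-CBS-oxazaborolidine (the enantiomer that delivers the 1R centre), BH3·SMe2, aryl as the large group] should give the (1R,2R)-alcohol F2, the carbinol epimer of 10. Chan–Lam etherification of F2 with [3,5-bis(benzyloxy)phenyl]boronic acid [Cu(OAc)2, pyridine, 4 Å molecular sieves, air, CH2Cl2, rt] arylates the oxygen with retention and should deliver 12. Any loss at the α-carbon of F1 is harmless, because C3 is equilibrated after ring closure.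

Step 10 (Heck reaction). The aryl vinyl ketone may polymerise or add the amine base, and the electron-rich aryl bromide may undergo slow oxidative addition and reductive loss of bromine, so that insertion is outrun. The fallback sets out from 14 and comes back at 17. Stille coupling of 14 with tributyl(vinyl)stannane [Pd(PPh3)4, toluene, 100 °C] should give vinylarene acid F3. Cross-metathesis of F3 with enone 16 (second-generation Hoveyda–Grubbs catalyst, CH2Cl2, 40 °C) should then give the E-enone 17 without base.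

Step 11 (ring closure). The activated acyl group, or the trifluoroacetic acid released, may be consumed by the enone arm (conjugate Friedel–Crafts alkylation by ring A of a second molecule, oligomerisation) before C-acylation is complete. The fallback sets out from 14 and comes back at 19; it closes the ring before the enone exists and then attaches the enone without base. Trifluoroacetic anhydride in CH2Cl2 should cyclise bromo acid 14 to bromoflavanone F4. Stille coupling with tributyl(vinyl)stannane [Pd(PPh3)4, toluene, 100 °C; neutral, so the base-labile flavanone is not opened] should give vinylflavanone F5. Cross-metathesis of F5 with 16 (second-generation Hoveyda–Grubbs catalyst, CH2Cl2, 40 °C) should give 19.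

**Further compounds**
F1 | step 6 | tert-butyl 4-[(2R)-2-[2-(benzyloxy)-5-bromophenyl]-3-[(tert-butyldimethylsilyl)oxy]propanoyl]phenyl carbonate | CC(C)(C)[Si](C)(C)OC[C@@H](c1cc(Br)ccc1OCc1ccccc1)C(=O)c1ccc(OC(=O)OC(C)(C)C)cc1
F2 | step 6 | tert-butyl 4-[(1R,2R)-2-[2-(benzyloxy)-5-bromophenyl]-3-[(tert-butyldimethylsilyl)oxy]-1-hydroxypropyl]phenyl carbonate | CC(C)(C)[Si](C)(C)OC[C@@H](c1cc(Br)ccc1OCc1ccccc1)[C@@H](O)c1ccc(OC(=O)OC(C)(C)C)cc1
F3 | step 10 | (2S,3R)-2-[2-(benzyloxy)-5-ethenylphenyl]-3-[3,5-bis(benzyloxy)phenoxy]-3-{4-[(tert-butoxycarbonyl)oxy]phenyl}propanoic acid | OC(=O)[C@@H](c1cc(C=C)ccc1OCc1ccccc1)[C@@H](Oc1cc(OCc2ccccc2)cc(OCc2ccccc2)c1)c1ccc(OC(=O)OC(C)(C)C)cc1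
F4 | step 11 | tert-butyl 4-[(2R,3S)-5,7-bis(benzyloxy)-3-[2-(benzyloxy)-5-bromophenyl]-4-oxo-3,4-dihydro-2H-chromen-2-yl]phenyl carbonate | Brc1ccc(OCc2ccccc2)c([C@@H]2C(=O)c3c(OCc4ccccc4)cc(OCc4ccccc4)cc3O[C@H]2c2ccc(OC(=O)OC(C)(C)C)cc2)c1
F5 | step 11 | tert-butyl 4-[(2R,3S)-5,7-bis(benzyloxy)-3-[2-(benzyloxy)-5-ethenylphenyl]-4-oxo-3,4-dihydro-2H-chromen-2-yl]phenyl carbonate | C=Cc1ccc(OCc2ccccc2)c([C@@H]2C(=O)c3c(OCc4ccccc4)cc(OCc4ccccc4)cc3O[C@H]2c2ccc(OC(=O)OC(C)(C)C)cc2)c1
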